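**Strategy.** The route rests on disconnecting the pyranone ring (ring C) of the flavanone across C3–C4 and O1–C2, which reduces the target to a hexasubstituted salicylaldehyde and phenylacetylene. A phenol-directed alkyne hydroacylation catalysed by [Rh(cod)(OMe)]2/dppf, followed in the same flask by a cinchona-thiourea-catalysed oxa-Michael closure, builds the pyranone and sets C2 as S in one operation. It exploits the β-aryloxy ketone unit O1–C2–C3–C4(=O) and the single free phenol beside the formyl group, which decides which oxygen closes the ring and so places the two different benzyl chains at C8 and C6. The precursor comes from two Friedel–Crafts benzylations and an ortho-formylation of 3,5-bis(benzyloxy)phenol with iteratively built benzylic alcohols.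

Key step: step 9

Of the quinine- and quinidine-derived thioureas, whichever delivers 2S on this substrate is used in step 9.

Remark on names: chain A = 2-(benzyloxy)-5-[2-(benzyloxy)benzyl]benzyl; chain B = 2-(benzyloxy)-5-{2-(benzyloxy)-5-[2-(benzyloxy)benzyl]benzyl}benzyl. Compounds 1, 2, 8 and 13 are taken as commercial.

Step 1
Reactants: 1 [4-(benzyloxy)-3-formylphenyl]boronic acid; 2 2-(benzyloxy)benzyl bromide
Product: 3 2-(benzyloxy)-5-[2-(benzyloxy)benzyl]benzaldehyde (chain A aldehyde)
Conditions: Pd(PPh3)4 (3 mol%), Na2CO3, DME/H2O, 80 °C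
Reagents that add atoms: none
Why: Suzuki–Miyaura benzyl–aryl cross-coupling, in which zerovalent palladium adds into the benzylic C–Br bond and the arylboronic acid transmetalates, should give the diarylmethane while the aldehyde and the benzyl ethers stay untouched.

Step 2
Reactants: 3 chain A aldehyde
Product: 4 {2-(benzyloxy)-5-[2-(benzyloxy)benzyl]phenyl}methanol (chain A alcohol)
Conditions: NaBH4, THF/MeOH, 0 °C
Reagents that add atoms: none
Why: Borohydride reduction of an aryl aldehyde to the benzylic alcohol is chemoselective beside aryl benzyl ethers and diarylmethane CH2 groups.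

Step 3
Reactants: 4 chain A alcohol
Product: 5 1-(benzyloxy)-4-[2-(benzyloxy)benzyl]-2-(bromomethyl)benzene (chain A bromide)
Conditions: PBr3, CH2Cl2, 0 °C
Reagents that add atoms: phosphorus tribromide, BrP(Br)Br
Why: Bromination of a 2-alkoxybenzylic alcohol with PBr3 (SN2 displacement on the alkyl phosphite) is the standard entry to this class of bromide, the class to which 2 belongs.

Step 4
Reactants: 5 chain A bromide; 1 [4-(benzyloxy)-3-formylphenyl]boronic acid
Product: 6 2-(benzyloxy)-5-{2-(benzyloxy)-5-[2-(benzyloxy)benzyl]benzyl}benzaldehyde (chain B aldehyde)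
Conditions: Pd(PPh3)4 (3 mol%), Na2CO3, DME/H2O, 80 °C
Reagents that add atoms: none
Why: A second Suzuki–Miyaura benzyl–aryl coupling repeats step 1 and adds one more ring together with its formyl handle.

Step 5
Reactants: 6 chain B aldehyde
Product: 7 (2-(benzyloxy)-5-{2-(benzyloxy)-5-[2-(benzyloxy)benzyl]benzyl}phenyl)methanol (chain B alcohol)
Conditions: NaBH4, THF/MeOH, 0 °C
Reagents that add atoms: none
Why: Borohydride reduction of the aryl aldehyde, as in step 2, should give the benzylic alcohol without touching the ethers.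

Step 6
Reactants: 8 3,5-bis(benzyloxy)phenol; 4 chain A alcohol
Product: 9 3,5-bis(benzyloxy)-2-(chain A)phenol
Conditions: Bi(OTf)3 (5 mol%), 8 in excess (3 equiv), slow addition of 4, CH2Cl2, 0 °C to rt
Reagents that add atoms: none
Why: Friedel–Crafts benzylation of the strongly nucleophilic phloroglucinol diether after ionisation of 4 should go ortho to the free hydroxyl (C2, flanked by OH and one benzyloxy group) and not to C4 between two benzyloxy groups, for steric reasons, and the excess of 8 suppresses double alkylation.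

Step 7
Reactants: 9 3,5-bis(benzyloxy)-2-(chain A)phenol
Product: 11 4,6-bis(benzyloxy)-3-(chain A)-2-hydroxybenzaldehyde, via hydroxymethylphenol 10 (not isolated)
Conditions: MgCl2, Et3N, (CH2O)n, MeCN, reflux; then 1 M HCl
Reagents that add atoms: paraformaldehyde (formaldehyde), C=O
Why: Magnesium-mediated ortho-formylation (Casnati–Skattebøl type) delivers formaldehyde through the magnesium phenoxide chelate only to the one free ortho carbon, and a second equivalent of formaldehyde oxidises 10 by hydride transfer, so the formyl group ends up between the free hydroxyl and a benzyloxy group.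

Step 8
Reactants: 11 4,6-bis(benzyloxy)-3-(chain A)-2-hydroxybenzaldehyde; 7 chain B alcohol
Product: 12 4,6-bis(benzyloxy)-3-(chain A)-5-(chain B)-2-hydroxybenzaldehyde
Conditions: Bi(OTf)3 (10 mol%), slow addition of 7, CH2Cl2/MeNO2, rt
Reagents that add atoms: none
Why: Friedel–Crafts benzylation at the last free core carbon should succeed because C5 lies between two benzyloxy groups, para to the hydroxyl and only meta to the formyl group, so it remains far more nucleophilic than the anisole-type rings of the chains.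

Step 9
Reactants: 12 4,6-bis(benzyloxy)-3-(chain A)-5-(chain B)-2-hydroxybenzaldehyde; 13 phenylacetylene
Product: 15 hepta-O-benzyl sarmentosumin D [(2S)-5,7-bis(benzyloxy)-8-(chain A)-6-(chain B)-2-phenylchroman-4-one], via chalcone 14 (not isolated)
Conditions: [Rh(cod)(OMe)]2 (2.5 mol%), dppf (5 mol%), 13 (1.5 equiv, slow addition), toluene, 80 °C; then 0 °C, quinine- or quinidine-derived 9-epi-thiourea N-[3,5-bis(trifluoromethyl)phenyl]-N'-(6'-methoxycinchonan-9-yl)thiourea (10 mol%, pseudoenantiomer giving the 2S flavanone), 0 °C to rt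
Reagents that add atoms: none
Why: The free phenol of 12 exchanges onto monovalent rhodium and directs oxidative addition of the neighbouring aldehyde C–H bond to a five-membered acyl(hydrido) chelate of trivalent rhodium that cannot decarbonylate, syn hydrometalation of 13 places rhodium on the unhindered terminal carbon, and reductive elimination forms the C3–C4 bond to give (E)-chalcone 14. The closest known reaction type is the rhodium-catalysed hydroacylation of alkynes with salicylaldehydes run in tandem with an oxo-Michael closure to chroman-4-ones, here coupled with the thiourea-catalysed asymmetric cyclisation of 2'-hydroxychalcones. The pyranone ring then closes by 6-endo-trig oxa-Michael addition of the phenol oxygen to C-β, which forms the O1–C2 bond. C2 is the only new stereocentre and is set under catalyst control, since the quinuclidine nitrogen deprotonates the phenol while the thiourea binds the enone carbonyl, so that the chosen pseudoenantiomer delivers the phenoxide to the Si face of C-β to give 2S. Linear and not branched insertion is secured by the steric bias of the terminal alkyne under the wide-bite dppf ligand, and the choice of ring oxygen is secured by the substrate, because only the hydroxyl between the formyl group and chain A is free while the other two oxygens are benzyl ethers, which puts chain A at C8 and chain B at C6. The base-free rhodium stage should keep 14 from closing before the chiral catalyst is added, because hydrogen-bonded 2'-hydroxy-6'-alkoxychalcones persist in neutral toluene.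

Step 10
Reactants: 15 hepta-O-benzyl sarmentosumin D
Product: 16 sarmentosumin D
Conditions: H2 (1 atm), Pd(OH)2/C, THF/MeOH, rt
Reagents that add atoms: none
Why: Neutral hydrogenolysis at room temperature should cleave the seven aryl benzyl ethers faster than the cyclic benzylic C2–O1 ether or the ketone and does not enolise C3, so the 2S configuration is kept.

**Compound list**

1 | [4-(benzyloxy)-3-formylphenyl]boronic acid | O=Cc1cc(B(O)O)ccc1OCc1ccccc1 | starting material
2 | 1-(benzyloxy)-2-(bromomethyl)benzene (2-(benzyloxy)benzyl bromide) | BrCc1ccccc1OCc1ccccc1 | starting material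
3 | 2-(benzyloxy)-5-[2-(benzyloxy)benzyl]benzaldehyde | O=Cc1cc(Cc2ccccc2OCc2ccccc2)ccc1OCc1ccccc1 | intermediate
4 | {2-(benzyloxy)-5-[2-(benzyloxy)benzyl]phenyl}methanol | OCc1cc(Cc2ccccc2OCc2ccccc2)ccc1OCc1ccccc1 | intermediate
5 | 1-(benzyloxy)-4-[2-(benzyloxy)benzyl]-2-(bromomethyl)benzene | BrCc1cc(Cc2ccccc2OCc2ccccc2)ccc1OCc1ccccc1 | intermediate
6 | 2-(benzyloxy)-5-{2-(benzyloxy)-5-[2-(benzyloxy)benzyl]benzyl}benzaldehyde | O=Cc1cc(Cc2cc(Cc3ccccc3OCc3ccccc3)ccc2OCc2ccccc2)ccc1OCc1ccccc1 | intermediate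
7 | (2-(benzyloxy)-5-{2-(benzyloxy)-5-[2-(benzyloxy)benzyl]benzyl}phenyl)methanol | OCc1cc(Cc2cc(Cc3ccccc3OCc3ccccc3)ccc2OCc2ccccc2)ccc1OCc1ccccc1 | intermediate
8 | 3,5-bis(benzyloxy)phenol | Oc1cc(OCc2ccccc2)cc(OCc2ccccc2)c1 | starting material
9 | 3,5-bis(benzyloxy)-2-{2-(benzyloxy)-5-[2-(benzyloxy)benzyl]benzyl}phenol | Oc1cc(OCc2ccccc2)cc(OCc2ccccc2)c1Cc1cc(Cc2ccccc2OCc2ccccc2)ccc1OCc1ccccc1 | intermediate
10 | 3,5-bis(benzyloxy)-2-{2-(benzyloxy)-5-[2-(benzyloxy)benzyl]benzyl}-6-(hydroxymethyl)phenol | OCc1c(O)c(Cc2cc(Cc3ccccc3OCc3ccccc3)ccc2OCc2ccccc2)c(OCc2ccccc2)cc1OCc1ccccc1 | intermediate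
11 | 4,6-bis(benzyloxy)-3-{2-(benzyloxy)-5-[2-(benzyloxy)benzyl]benzyl}-2-hydroxybenzaldehyde | O=Cc1c(O)c(Cc2cc(Cc3ccccc3OCc3ccccc3)ccc2OCc2ccccc2)c(OCc2ccccc2)cc1OCc1ccccc1 | intermediate
12 | 4,6-bis(benzyloxy)-3-{2-(benzyloxy)-5-[2-(benzyloxy)benzyl]benzyl}-5-(2-(benzyloxy)-5-{2-(benzyloxy)-5-[2-(benzyloxy)benzyl]benzyl}benzyl)-2-hydroxybenzaldehyde | O=Cc1c(O)c(Cc2cc(Cc3ccccc3OCc3ccccc3)ccc2OCc2ccccc2)c(OCc2ccccc2)c(Cc2cc(Cc3cc(Cc4ccccc4OCc4ccccc4)ccc3OCc3ccccc3)ccc2OCc2ccccc2)c1OCc1ccccc1 | intermediate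
13 | phenylacetylene (ethynylbenzene) | C#Cc1ccccc1 | starting material
14 | (E)-1-[4,6-bis(benzyloxy)-3-(chain A)-5-(chain B)-2-hydroxyphenyl]-3-phenylprop-2-en-1-one | O=C(/C=C/c2ccccc2)c1c(O)c(Cc2cc(Cc3ccccc3OCc3ccccc3)ccc2OCc2ccccc2)c(OCc2ccccc2)c(Cc2cc(Cc3cc(Cc4ccccc4OCc4ccccc4)ccc3OCc3ccccc3)ccc2OCc2ccccc2)c1OCc1ccccc1 | intermediate
15 | (2S)-5,7-bis(benzyloxy)-8-{2-(benzyloxy)-5-[2-(benzyloxy)benzyl]benzyl}-6-(2-(benzyloxy)-5-{2-(benzyloxy)-5-[2-(benzyloxy)benzyl]benzyl}benzyl)-2-phenylchroman-4-one | O=C1C[C@@H](c2ccccc2)Oc2c(Cc3cc(Cc4ccccc4OCc4ccccc4)ccc3OCc3ccccc3)c(OCc3ccccc3)c(Cc3cc(Cc4cc(Cc5ccccc5OCc5ccccc5)ccc4OCc4ccccc4)ccc3OCc3ccccc3)c(OCc3ccccc3)c21 | intermediate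
16 | sarmentosumin D, (2S)-5,7-dihydroxy-8-[2-hydroxy-5-(2-hydroxybenzyl)benzyl]-6-{2-hydroxy-5-[2-hydroxy-5-(2-hydroxybenzyl)benzyl]benzyl}-2-phenylchroman-4-one | O=C1C[C@@H](c2ccccc2)Oc2c(Cc3cc(Cc4ccccc4O)ccc3O)c(O)c(Cc3cc(Cc4cc(Cc5ccccc5O)ccc4O)ccc3O)c(O)c21 | target

**Count.** Total step count: 10. Longest linear sequence: 8 steps (steps 1, 2, 3, 4, 5, 8, 9, 10).

**Steps most likely to fail**

Step 9. The alkyne may insert with the opposite regiochemistry (branched enone), the ring may close before or outside the control of the chiral catalyst so that the face of C-β is chosen poorly, or reversible ring opening may erode the configuration at C2. The fallback forms the same two bonds in separate, stereospecific operations of known chemistry. It sets out from 12 and comes back at 15. Thioacetalisation of 12 with propane-1,3-dithiol (BF3·OEt2, CH2Cl2, 0 °C) should give the 2-aryl-1,3-dithiane F1. Its dianion (n-BuLi, 2.2 equiv, THF, −78 to −20 °C; Corey–Seebach umpolung) opens (S)-styrene oxide at the terminal carbon and forms C3–C4, giving the (R)-hydroxy dithiane F2. Intramolecular Mitsunobu etherification (PPh3, DIAD, THF, 0 °C) forms O1–C2 with inversion, giving the (2S)-flavan-4-one dithioketal F3. Alkylative hydrolysis (MeI, CaCO3, MeCN/H2O, 45 °C) then gives 15.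

Step 8. The benzylic electrophile may alkylate a chain ring instead of the formyl-deactivated core carbon, or alcohol 7 may oligomerise with itself. The fallback replaces electrophilic substitution by cross-coupling. It sets out from 11 (with 7) and comes back at 12. Bromination of 11 at the only free core carbon (NBS, MeCN, 0 °C) should give the 5-bromo aldehyde F4. Alcohol 7 is converted with PBr3 (CH2Cl2, 0 °C) into the chain B bromide F5 and then by borylation (B2pin2, Pd2(dba)3, P(4-MeOC6H4)3, KOAc, toluene, 50 °C) into the chain B benzyl pinacol boronate F6. Suzuki–Miyaura coupling of F4 with F6 (Pd(OAc)2, SPhos, K3PO4, toluene/H2O, 80 °C) gives 12.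

Step 6. Alkylation may occur at the carbon between the two benzyloxy groups or twice on the same ring. The fallback uses a boron template that can only deliver to the ortho carbon. It sets out from 8 (with aldehyde 3) and comes back at 9. Condensation of 8, 3 and phenylboronic acid (cat. propionic acid, toluene, reflux, water removal) should give the 2-phenyl-4-aryl-4H-1,3,2-benzodioxaborin F7 (racemic at C4). Ionic hydrogenation of its benzylic C–O bond (Et3SiH, TFA, CH2Cl2, 0 °C) gives 9.

**Further compounds**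

F1 | step 9 | 2-[4,6-bis(benzyloxy)-3-(chain A)-5-(chain B)-2-hydroxyphenyl]-1,3-dithiane | C1CSC(SC1)c1c(O)c(Cc2cc(Cc3ccccc3OCc3ccccc3)ccc2OCc2ccccc2)c(OCc2ccccc2)c(Cc2cc(Cc3cc(Cc4ccccc4OCc4ccccc4)ccc3OCc3ccccc3)ccc2OCc2ccccc2)c1OCc1ccccc1
F2 | step 9 | (1R)-2-{2-[4,6-bis(benzyloxy)-3-(chain A)-5-(chain B)-2-hydroxyphenyl]-1,3-dithian-2-yl}-1-phenylethan-1-ol | c1ccccc1[C@H](O)CC1(SCCCS1)c1c(O)c(Cc2cc(Cc3ccccc3OCc3ccccc3)ccc2OCc2ccccc2)c(OCc2ccccc2)c(Cc2cc(Cc3cc(Cc4ccccc4OCc4ccccc4)ccc3OCc3ccccc3)ccc2OCc2ccccc2)c1OCc1ccccc1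
F3 | step 9 | (2S)-5,7-bis(benzyloxy)-8-(chain A)-6-(chain B)-2-phenylspiro[chromane-4,2'-[1,3]dithiane] | C1CSC2(SC1)C[C@@H](c1ccccc1)Oc1c(Cc3cc(Cc4ccccc4OCc4ccccc4)ccc3OCc3ccccc3)c(OCc3ccccc3)c(Cc3cc(Cc4cc(Cc5ccccc5OCc5ccccc5)ccc4OCc4ccccc4)ccc3OCc3ccccc3)c(OCc3ccccc3)c12
F4 | step 8 | 4,6-bis(benzyloxy)-5-bromo-3-(chain A)-2-hydroxybenzaldehyde | O=Cc1c(O)c(Cc2cc(Cc3ccccc3OCc3ccccc3)ccc2OCc2ccccc2)c(OCc2ccccc2)c(Br)c1OCc1ccccc1
F5 | step 8 | 1-(benzyloxy)-4-{2-(benzyloxy)-5-[2-(benzyloxy)benzyl]benzyl}-2-(bromomethyl)benzene (chain B bromide) | BrCc1cc(Cc2cc(Cc3ccccc3OCc3ccccc3)ccc2OCc2ccccc2)ccc1OCc1ccccc1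
F6 | step 8 | 2-(chain B)-4,4,5,5-tetramethyl-1,3,2-dioxaborolane (chain B benzyl pinacol boronate) | CC1(C)OB(Cc2cc(Cc3cc(Cc4ccccc4OCc4ccccc4)ccc3OCc3ccccc3)ccc2OCc2ccccc2)OC1(C)C
F7 | step 6 | 5,7-bis(benzyloxy)-4-{2-(benzyloxy)-5-[2-(benzyloxy)benzyl]phenyl}-2-phenyl-4H-1,3,2-benzodioxaborin (racemic) | c1ccccc1B1Oc2cc(OCc3ccccc3)cc(OCc3ccccc3)c2C(c2cc(Cc3ccccc3OCc3ccccc3)ccc2OCc2ccccc2)O1
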